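All runs were generated by integration for substances that don't exist, noise included.

Take the easy step first, the slope of a curve: if monomer enters chains at a rate proportional to [free monomer], the slope of a run shows how much free monomer is left, whatever else may be taking it. The choice of the next flask hangs on that reading.

| flask | free monomer | initiator | temperature | remark | time |
|---|---|---|---|---|---|
| south-west | 0.10 M | 1.6 mM | 10 °C | run made earlier |  |
| south-east | 0.15 M | 1.6 mM | 43 °C | run made earlier |  |
| west | 0.20 M | 2.4 mM | 10 °C | run made earlier |  |
| Monday's | 0.20 M | 1.6 mM | −5 °C |  | 1.0 h |
| Friday's | 0.20 M | 1.6 mM | 55 °C |  | 1.0 h |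
| Wednesday's | 0.20 M | 1.6 mM | 25 °C |  | 1.0 h |

- south-west (time / min: monomer in chains / %): 4.00: 1.7; 10.0: 4.4; 20.0: 8.8; 30.0: 12.5
- south-east (time / min: monomer in chains / %): 0.667: 6.3; 2.00: 17.5; 4.00: 30.4; 6.00: 37.8
- west (time / min: monomer in chains / %): 4.00: 2.3; 10.0: 4.5; 20.0: 9.6; 30.0: 13.9

(each reading ± 0.5 percentage points)

1. the best flask by amount of monomer in chains, in percent of the free monomer charged; "all alike" if 1.5 percentage points covers them all (Monday's / Friday's / Wednesday's / all alike)
2. amount of monomer in chains at the end, in percent of the free monomer charged, Monday's
3. amount of monomer in chains at the end, in percent of the free monomer charged, Friday's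
4. amount of monomer in chains at the end, in percent of the free monomer charged, Wednesday's

The south-east run opens at a slope of 0.0945 /min, and between its last two readings the slope is 0.0370 /min. So about 39.2% of the free monomer is left and 60.8% has gone, but the chains hold about 34.1%. That makes 56.1%: call this part of the free monomer gone that stands in chains the chain share, a selectivity. It is a reading, it carries the scatter, and I assume it holds in the flasks to come.

If chains grow with rate constant k, free monomer leaves at k/s. The south-west run gives 0.00440 /min, and taking ln k as linear in temperature through the two runs, which interpolates for Wednesday's but extrapolates below them for Monday's and above them for Friday's, my own reckoning for chains = s(1 − exp(−kt/s)) is: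

Monday's: k = 0.00109 /min, chains 6.18%

Wednesday's: k = 0.0177 /min, chains 47.7%

Friday's: k = 0.288 /min, chains 56.1%

So I would run Friday's, the hot flask, which takes its share of nearly all the charge and ends above Wednesday's.

The forecast reads the same bend differently, “This suggests a ceiling-temperature equilibrium”, and so chooses Wednesday's, with 3.5% for Monday's, 40% for Friday's and 68% for Wednesday's.

The flasks give 4.72% for Monday's, 66.9% for Friday's and 52.3% for Wednesday's, so the best is Friday's.

    initiator → 2 initiating radical (k = 0.00359 /min, Ea = 104 kJ/mol)
    free monomer + initiating radical → growing radical + monomer in chains (k = 1.21 × 10⁶ /M/s, Ea = 24.0 kJ/mol)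
    free monomer + growing radical → monomer in chains + growing radical, rate k3*[growing radical]*[free monomer] (k = 31100 /M/s, Ea = 23.0 kJ/mol)
    2 growing radical → dead chain (k = 8.00 × 10⁸ /M/s, Ea = 8.00 kJ/mol)
    free monomer → decomposition product (k = 6.29 × 10⁻⁵ /min, Ea = 109 kJ/mol)
    2 free monomer → homo dimer (k = 0.0505 /M/min, Ea = 68.0 kJ/mol)
    (constants at 25 °C)

Friday's has converted 99.0% of its free monomer and its chain share is 67.6%, so the bend marked a rival for the monomer, not an equilibrium. The homo dimer step, together with the step that ends growing radicals as dead chain, holds Friday's chains down, and the same flask without the homo dimer step reaches 95.2%. Wednesday's chain share is close, 63.9%, but by the hour its conversion is lower, at 81.9%, which gives its 52.3%. In Monday's the main reason for its 4.72% is the step that ends growing radicals as dead chain: the same flask without that step reaches 99.7%.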